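# Proposed synthesis of hansfordiol G (15) by electroreductive doubly decarboxylative coupling across C12'–C13'

The side chain is numbered C1' (benzylic) to C17' (methyl). Compound numbers are those of the step list and the compound list below.

## The problem

Hansfordiol G (15) is a 5-alkylresorcinol with an unbranched seventeen-carbon chain, a Z olefin at C8'=C9' and one secondary carbinol of S configuration at C15'. No ring has to be built, so the task is chain assembly with control of one olefin geometry and one stereocentre. The C15' stereocentre stands alone, and nothing else in the molecule can relay stereochemistry to it. It is flanked by an ethyl group and a long n-alkyl chain, two substituents that small chiral reagents distinguish poorly. It must therefore come from an enzyme pocket, a chiral-pool piece, or a bond formation in which the oxygen is the discriminating element. The Z olefin must be installed with high geometric purity and then kept away from conditions that isomerise it, such as metal hydrides, reversible radical additions and strong acid. The resorcinol ring is electron-rich, easily oxidised and easily attacked by electrophiles. It needs a protecting group that survives base, hydride, hydrogenation and electrolysis and is removed without harming the olefin or the carbinol. The enabling feature is the unfunctionalised pentamethylene C10'–C14' between the olefin and the oxygen-bearing carbon. At its central bond C12'–C13' the two radicals are a pent-4-enyl-type radical at C12' and a 3-oxopentyl radical at C13'. The first can close onto C8'=C9' only by slow 4-exo or 5-endo modes, and the second can only undergo a degenerate acyl shift. That bond can therefore be made by a radical-based nickel coupling of two carboxylic acid derivatives.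

## Retrosynthesis

**15 ⇒ 14 (phenol O–C bonds).** The last operation is release of the two phenols from bis(methoxymethyl) ether 14. Methyl ethers would need a boron trihalide, which endangers the carbinol and the olefin. Benzyl ethers would need hydrogenolysis, which reduces the olefin. Aryl silyl ethers are doubtful under the strongly basic ylide chemistry. The acetal ethers survive base, hydrogenation, oxidation, carbodiimide coupling and cathodic electrolysis, and fall to dilute methanolic acid that leaves the isolated olefin and the non-allylic alcohol alone.

**14 ⇒ 13 (C15'–H bond).** The stereocentre is taken back to ketone 13. Carrying the carbinol into the coupling in a preformed, protected chiral C5 acid would cost several extra steps on the small fragment, whereas 4-oxohexanoic acid 11 is commercial and its ketone is inert in the coupling. The forward reaction must distinguish ethyl from a long chain, which calls for an enzyme and not a small-molecule reductant.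

**13 ⇒ 10 + 12 (C12'–C13' bond, key disconnection).** Cutting the pentamethylene at its centre gives redox-active esters 10 and 12, both derived from carboxylic acids. The neighbouring cuts are worse:
- C11'–C12' would place a homoallylic radical at C11', whose reversible 3-exo closure scrambles the Z geometry.
- C10'–C11' would require an allylic radical.
- C13'–C14' would pair a hex-5-enyl-type radical, which closes 5-exo rapidly, with an easily reduced α-keto radical.

The C17 target is thereby reduced to a C12 fragment carrying the arene and the olefin and a five-carbon commercial keto acid. The forward reaction must favour cross- over homo-coupling, leave the olefin geometry intact, and tolerate a ketone and two acetals.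

**10 ⇒ 9 and 12 ⇒ 11 (acyl C–O bonds).** Each redox-active ester comes from its acid, 9 or 11, by a single carbodiimide esterification. Nothing is asked beyond neutral conditions.

**9 ⇒ 6 + 7 (C8'=C9' double bond).** Acid 9 is opened at the olefin to aldehyde 6 (C1'–C8') and phosphonium salt 7 (C9'–C12' plus the carboxyl carbon that is later lost as CO2). A non-stabilised ylide under lithium-free conditions is the shortest reliable entry to a Z-disubstituted olefin. Salt 7 is commercial and brings the carboxyl group unprotected. An alkyne semi-hydrogenation would need more steps.

**6 ⇒ 5 ⇒ 4 ⇒ 2 + 3 (aryl–C1' bond).** Aldehyde 6 comes from alcohol 5 by oxidation, 5 from arylalkyne 4 by hydrogenation, and 4 from aryl bromide 2 and oct-7-yn-1-ol 3 by an sp2–sp coupling. Alkynol 3 supplies all eight carbons C1'–C8' with oxygen already on the right terminus. The alkyne is hydrogenated before any olefin exists, so no selectivity is needed.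

**2 ⇒ 1 (phenol protection).** Bromide 2 is the bis(methoxymethyl) ether of commercial 5-bromobenzene-1,3-diol 1.

## Roads not taken

**Alternative 1:** Cut C15'–C16' and add the ethyl group last by lithiation–borylation.
- Forward key step: the primary carbamate A2 carries the whole C1'–C15' chain. It would be deprotonated enantioselectively at C15' by an alkyllithium–chiral diamine base (the sparteine class) and trapped with ethylboronic ester A3. On warming, ethyl migrates from boron to carbon with loss of the carbamate to give secondary boronic ester A1, which is oxidised to the carbinol with retention.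
- Merits: the stereocentre is set by reagent control in which the oxygen substituent, not the ethyl/alkyl difference, is the handle. The reaction class is well precedented for primary alkyl carbamates and its outcome is predictable.
- Weak points: a stoichiometric organolithium and a stoichiometric chiral diamine are used at low temperature on the most advanced intermediate. The phenols must carry bulky silyl groups, because acetal ethers would direct ring lithiation between the two oxygens. The sequence is linear, since the last carbon–carbon bond adds only two carbons, and an oxidation and a desilylation follow.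
- Comparison: in stereochemical predictability this road is at least equal and probably superior to the enzymatic reduction of 13, and its step count is similar. The chosen plan sets against it a convergent C12 + C5 union at room temperature from bench-stable esters and no stoichiometric chiral reagent, and accepts enzyme screening in return.

**Alternative 2:** Cut both bonds flanking the olefin, C7'–C8' and C9'–C10', and supply C8'=C9' as cis-dichloride A5.
- Forward key step: in one flask Grignard reagent A6 would be coupled once with excess A5 under zerovalent palladium–phosphine catalysis to Z-alkenyl chloride A7. After evaporation of the excess dichloride, A7 would be coupled with the chiral Grignard reagent A8 under iron catalysis to give silyl ether A4.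
- Merits: the Z geometry is purchased and passed through two stereoretentive couplings. That is a stronger guarantee than the Wittig reaction of the chosen plan. The union is three-component and central.
- Weak points: both Grignard reagents come from bromides that each need several steps. A8 already contains the C15' stereocentre, so the stereochemical problem is moved to a fragment synthesis and not solved. Monoalkylation needs a large excess of a volatile dichloride. Alkyl Grignard reagents with β-hydrogens can reduce or homocouple under palladium. The overall step count is clearly higher.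
- Comparison: this road is better on olefin geometry. The chosen plan sets against it a shorter sequence, commercial partners for both late fragments, and a key step that needs no organomagnesium reagents.

**Alternative 3:** Cut C14'–C15' and set the stereocentre while joining the chain.
- Forward key step: a chiral nickel–bis(oxazoline) hydride catalyst with a hydrosilane would add to the terminal C13'=C14' olefin of diene A10. The resulting primary alkylnickel would couple enantioconvergently with racemic α-bromo ester A11 to give benzoate A9.
- Merits: bond and stereocentre form in one step. The catalyst discriminates acyloxy from ethyl from hydrogen at the stereogenic carbon, so the similarity of ethyl and the long chain is irrelevant. On paper the sequence is about one step shorter than the chosen plan.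
- Weak points: nickel hydrides are the species that chain-walk and isomerise olefins. The catalyst must choose the terminal olefin over C8'=C9' and must not walk from C14' toward the allylic C10' position, where the Z geometry would be lost. A11 is hydrolytically labile and must be made and used fresh. The benzoate needs a basic cleavage separate from the acidic acetal removal.
- Comparison: this road is shorter and more elegant in stereocontrol. The chosen plan sets against it a key step that generates no metal hydride and so does not threaten the Z olefin, and crystalline, storable coupling partners. It pays with a separate reduction step.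

Key step: step 8

## Route

Assumption: a Prelog-type ketoreductase that accepts ethyl n-alkyl ketones is taken to be identifiable from commercial enzyme panels; no particular enzyme is presumed.

Step 1
Reactants: 1 5-bromobenzene-1,3-diol
Product: 2 1-bromo-3,5-bis(methoxymethoxy)benzene
Conditions: MOMCl (3 equiv), i-Pr2NEt (4 equiv), CH2Cl2, 0 °C → rt
Reagents that add atoms: chloromethyl methyl ether, COCCl
Why: O-alkylation of both phenols by the reactive α-chloro ether under amine base (methoxymethyl ether formation); the aryl bromide is untouched.

Step 2
Reactants: 2 1-bromo-3,5-bis(methoxymethoxy)benzene; 3 oct-7-yn-1-ol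
Product: 4 8-[3,5-bis(methoxymethoxy)phenyl]oct-7-yn-1-ol
Conditions: PdCl2(PPh3)2 (3 mol %), CuI (5 mol %), Et3N/THF, degassed, 65 °C
Reagents that add atoms: none
Why: Sonogashira coupling: zerovalent palladium inserts into the aryl C–Br bond, the copper acetylide of 3 transmetalates and reductive elimination forms the aryl–alkynyl bond; the free hydroxyl and the acetal ethers are inert in the amine medium.

Step 3
Reactants: 4 8-[3,5-bis(methoxymethoxy)phenyl]oct-7-yn-1-ol
Product: 5 8-[3,5-bis(methoxymethoxy)phenyl]octan-1-ol
Conditions: H2 (1 atm), 10% Pd/C, EtOAc, rt
Reagents that add atoms: none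
Why: Heterogeneous catalytic hydrogenation saturates the arylalkyne; aryl methoxymethyl ethers and the primary alcohol are stable to H2 over Pd/C in neutral solvent, and no olefin is present yet.

Step 4
Reactants: 5 8-[3,5-bis(methoxymethoxy)phenyl]octan-1-ol
Product: 6 8-[3,5-bis(methoxymethoxy)phenyl]octanal
Conditions: Dess–Martin periodinane (1.2 equiv), CH2Cl2, 0 °C → rt
Reagents that add atoms: none
Why: Dess–Martin oxidation stops at the aldehyde under near-neutral conditions that leave the acid-labile acetal ethers and the electron-rich ring intact.

Step 5
Reactants: 6 8-[3,5-bis(methoxymethoxy)phenyl]octanal; 7 (4-carboxybutyl)triphenylphosphonium bromide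
Product: 9 (5Z)-13-[3,5-bis(methoxymethoxy)phenyl]tridec-5-enoic acid, via sodium 5-(triphenylphosphoranylidene)pentanoate 8 (not isolated)
Conditions: 7 (2 equiv), NaN(SiMe3)2 (4 equiv), THF, 0 °C; then 6, −78 °C → rt; dilute HCl to pH 4, 0 °C
Reagents that add atoms: none
Why: Wittig olefination with a non-stabilised ylide under lithium-free conditions forms the cis-oxaphosphetane kinetically and hence the Z olefin C8'=C9'; the second equivalent of base holds the carboxyl group as its sodium salt, so the acid needs no protection.

Step 6
Reactants: 9 (5Z)-13-[3,5-bis(methoxymethoxy)phenyl]tridec-5-enoic acid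
Product: 10 1,3-dioxoisoindolin-2-yl (5Z)-13-[3,5-bis(methoxymethoxy)phenyl]tridec-5-enoate
Conditions: N-hydroxyphthalimide (1.1 equiv), N,N'-diisopropylcarbodiimide (1.1 equiv), DMAP (10 mol %), CH2Cl2, rt
Reagents that add atoms: N-hydroxyphthalimide, O=C1c2ccccc2C(=O)N1O
Why: Carbodiimide (Steglich-type) esterification through the O-acylisourea gives the redox-active ester under neutral conditions that touch neither the olefin geometry nor the acetals.

Step 7
Reactants: 11 4-oxohexanoic acid
Product: 12 1,3-dioxoisoindolin-2-yl 4-oxohexanoate
Conditions: N-hydroxyphthalimide (1.1 equiv), N,N'-diisopropylcarbodiimide (1.1 equiv), DMAP (10 mol %), CH2Cl2, rt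
Reagents that add atoms: N-hydroxyphthalimide, O=C1c2ccccc2C(=O)N1O
Why: The same carbodiimide esterification; the γ-keto group does not interfere, as in the well-known redox-active esters of γ-keto acids.

Step 8
Reactants: 10 1,3-dioxoisoindolin-2-yl (5Z)-13-[3,5-bis(methoxymethoxy)phenyl]tridec-5-enoate; 12 1,3-dioxoisoindolin-2-yl 4-oxohexanoate
Product: 13 (9Z)-17-[3,5-bis(methoxymethoxy)phenyl]heptadec-9-en-3-one
Conditions: 12 (3 equiv), NiCl2·6H2O (20 mol %), 2,2':6',2''-terpyridine (20 mol %), AgNO3 (0.5 equiv), DMF, Mg anode/reticulated vitreous carbon cathode, undivided cell, constant current, rt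
Reagents that add atoms: none
Why: Cathodic reduction generates low-valent (monovalent or zerovalent) nickel–terpyridine, which transfers one electron to each N-hydroxyphthalimide ester; the radical anions fragment to phthalimide anion, CO2 and the primary radicals at C12' (from 10) and C13' (from 12). One radical is captured at nickel, the second adds to the resulting alkylnickel, and reductive elimination from the trivalent dialkylnickel forms the C12'–C13' bond, while the magnesium anode supplies the electrons, Mg2+ pairs with phthalimide, and silver deposited on the cathode from AgNO3 tempers direct reduction of the esters. The closest known reaction type is the nickel-electrocatalytic doubly decarboxylative C(sp3)–C(sp3) coupling of two alkyl redox-active esters, the reductive counterpart of mixed Kolbe electrolysis, which is established for primary–primary pairs. No ring closes and no stereocentre is formed. The selectivity needed is cross- over homo-coupling; it is secured statistically by the threefold excess of the inexpensive 12, whose homodimer is a small diketone that separates easily, as does the tetra-acetal homodimer of 10. Olefin integrity is secured by the position of the radical: the C12' radical is of pent-4-enyl type, for which 4-exo and 5-endo closure onto C8'=C9' are too slow to compete with capture by nickel, and the 3-oxopentyl radical can only undergo a degenerate 1,2-acyl shift. The dialkyl ketone, the acetal ethers and the electron-rich arene are not reduced at the potential of the nickel catalyst, and a reducing medium cannot oxidise the arene as an anodic Kolbe coupling would.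

Step 9
Reactants: 13 (9Z)-17-[3,5-bis(methoxymethoxy)phenyl]heptadec-9-en-3-one
Product: 14 (3S,9Z)-17-[3,5-bis(methoxymethoxy)phenyl]heptadec-9-en-3-ol
Conditions: Prelog-selective NADPH-dependent ketoreductase (alcohol dehydrogenase), NADP+ (cat.), i-PrOH (20% v/v), nonionic surfactant, KH2PO4/K2HPO4 buffer pH 7, 30 °C
Reagents that add atoms: none
Why: Enzymatic ketone reduction following the Prelog rule: with ethyl in the small pocket and the long chain in the large pocket, hydride from the cofactor is delivered to the Re face of C15', which gives the S carbinol; propan-2-ol regenerates the cofactor, and pH 7 leaves the acetals and the olefin untouched.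

Step 10
Reactants: 14 (3S,9Z)-17-[3,5-bis(methoxymethoxy)phenyl]heptadec-9-en-3-ol
Product: 15 hansfordiol G, 5-[(8Z,15S)-15-hydroxyheptadec-8-en-1-yl]benzene-1,3-diol
Conditions: HCl (ca. 1 M) in MeOH, rt → 40 °C
Reagents that add atoms: none
Why: Acid-catalysed acetal exchange (methanolysis of the methoxymethyl ethers) frees both phenols, methanol trapping the methoxymethyl cation as dimethoxymethane; the isolated Z olefin and the non-allylic secondary alcohol are inert to dilute methanolic acid, so C15' is not touched.

## Compound list

1 | 5-bromobenzene-1,3-diol | Oc1cc(O)cc(Br)c1 | starting material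
2 | 1-bromo-3,5-bis(methoxymethoxy)benzene | COCOc1cc(Br)cc(OCOC)c1 | intermediate
3 | oct-7-yn-1-ol | C#CCCCCCCO | starting material
4 | 8-[3,5-bis(methoxymethoxy)phenyl]oct-7-yn-1-ol | OCCCCCCC#Cc1cc(OCOC)cc(OCOC)c1 | intermediate
5 | 8-[3,5-bis(methoxymethoxy)phenyl]octan-1-ol | OCCCCCCCCc1cc(OCOC)cc(OCOC)c1 | intermediate
6 | 8-[3,5-bis(methoxymethoxy)phenyl]octanal | O=CCCCCCCCc1cc(OCOC)cc(OCOC)c1 | intermediate
7 | (4-carboxybutyl)triphenylphosphonium bromide | OC(=O)CCCC[P+](c1ccccc1)(c1ccccc1)c1ccccc1.[Br-] | starting material
8 | sodium 5-(triphenylphosphoranylidene)pentanoate (ylide, not isolated) | [Na+].[O-]C(=O)CCCC=P(c1ccccc1)(c1ccccc1)c1ccccc1 | intermediate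
9 | (5Z)-13-[3,5-bis(methoxymethoxy)phenyl]tridec-5-enoic acid | OC(=O)CCC/C=C\CCCCCCCc1cc(OCOC)cc(OCOC)c1 | intermediate
10 | 1,3-dioxoisoindolin-2-yl (5Z)-13-[3,5-bis(methoxymethoxy)phenyl]tridec-5-enoate | O=C(CCC/C=C\CCCCCCCc1cc(OCOC)cc(OCOC)c1)ON1C(=O)c2ccccc2C1=O | intermediate
11 | 4-oxohexanoic acid | CCC(=O)CCC(=O)O | starting material
12 | 1,3-dioxoisoindolin-2-yl 4-oxohexanoate | CCC(=O)CCC(=O)ON1C(=O)c2ccccc2C1=O | intermediate
13 | (9Z)-17-[3,5-bis(methoxymethoxy)phenyl]heptadec-9-en-3-one | CCC(=O)CCCCC/C=C\CCCCCCCc1cc(OCOC)cc(OCOC)c1 | intermediate
14 | (3S,9Z)-17-[3,5-bis(methoxymethoxy)phenyl]heptadec-9-en-3-ol | CC[C@H](O)CCCCC/C=C\CCCCCCCc1cc(OCOC)cc(OCOC)c1 | intermediate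
15 | hansfordiol G, 5-[(8Z,15S)-15-hydroxyheptadec-8-en-1-yl]benzene-1,3-diol | CC[C@H](O)CCCCC/C=C\CCCCCCCc1cc(O)cc(O)c1 | target

## Step count and least certain steps

Total: 10 steps. Longest linear sequence: 9 steps (steps 1–6, 8, 9 and 10 from 1); step 7 is a one-step branch.

**Step 8 (key step).**
- Risk: loss of the valuable partner through homodimerisation and premature reduction of its radical to the alkane. Both esters are primary and of similar reduction potential, so the catalyst cannot tell them apart and only stoichiometry steers the outcome. β-Hydride elimination at alkylnickel intermediates could also generate a nickel hydride that isomerises the Z olefin.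
- Fallback: an ionic route that keeps the carboxyl carbon of 9 as C13' and makes the C13'–C14' bond by azaenolate alkylation. It sets out from 9 and returns at 13.
  - LiAlH4 in THF at 0 °C would reduce 9 to (5Z)-13-[3,5-bis(methoxymethoxy)phenyl]tridec-5-en-1-ol F1.
  - I2, PPh3 and imidazole in CH2Cl2 would convert F1 into 1-[(8Z)-13-iodotridec-8-en-1-yl]-3,5-bis(methoxymethoxy)benzene F2.
  - Butan-2-one N,N-dimethylhydrazone F3 would be prepared by condensation of butan-2-one with N,N-dimethylhydrazine. It would be deprotonated at its methyl group with LiN(i-Pr)2 in THF at −78 °C, where kinetic deprotonation goes to the less substituted α-carbon, and alkylated with F2. This gives the N,N-dimethylhydrazone of (9Z)-17-[3,5-bis(methoxymethoxy)phenyl]heptadec-9-en-3-one F4.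
  - Hydrolysis with aqueous Cu(OAc)2 in THF at rt would release 13.

**Step 9.**
- Risk: poor conversion because the very lipophilic C17 ketone is barely available to an enzyme in aqueous buffer, and incomplete discrimination between ethyl and the long chain in the enzyme pockets, which would lower the enantiomeric purity.
- Fallback: racemic reduction followed by kinetic resolution in an organic solvent, where solubility is no issue. It sets out from 13 and returns at 14.
  - NaBH4 in MeOH at 0 °C would give racemic (9Z)-17-[3,5-bis(methoxymethoxy)phenyl]heptadec-9-en-3-ol F5.
  - Immobilised Candida antarctica lipase B with commercial vinyl acetate in hexane at rt should acylate the R enantiomer (Kazlauskas rule; ethyl fits the medium pocket, the long chain does not). This gives (3R,9Z)-17-[3,5-bis(methoxymethoxy)phenyl]heptadec-9-en-3-yl acetate F6 and leaves 14, which is separated by chromatography.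
  - F6 can be recycled by K2CO3 in MeOH to (3R,9Z)-17-[3,5-bis(methoxymethoxy)phenyl]heptadec-9-en-3-ol F7 and Dess–Martin oxidation back to 13.

**Step 5.**
- Risk: erosion of Z selectivity through stereochemical drift of the oxaphosphetane if lithium salts or higher temperatures intervene, and sluggish reaction of the poorly soluble dianionic ylide. An E isomer would be hard to remove later.
- Fallback: the geometry is fixed on a small iodoalkene and transferred by a stereoretentive cross-coupling. It sets out from 6 and returns at 9.
  - Stork–Zhao olefination of 6 with commercial (iodomethyl)triphenylphosphonium iodide and NaN(SiMe3)2 in THF/DMPU at −78 °C would give 1-[(8Z)-9-iodonon-8-en-1-yl]-3,5-bis(methoxymethoxy)benzene F8.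
  - Negishi coupling with commercial BrZn(CH2)3CO2Et and Pd(PPh3)4 in THF at rt would give ethyl (5Z)-13-[3,5-bis(methoxymethoxy)phenyl]tridec-5-enoate F9 with retention of geometry.
  - LiOH in THF/H2O would give 9.

**Step 2.**
- Risk: oxidative homocoupling of the alkynol by traces of oxygen and slow oxidative addition into the electron-rich aryl bromide, leaving the coupling incomplete.
- Fallback: an sp2–sp3 coupling that needs no alkyne. It sets out from 2 and returns at 5, bypassing 4 and step 3.
  - Commercial oct-7-en-1-ol would be hydroborated with 9-borabicyclo[3.3.1]nonane (2.2 equiv, THF, rt; the excess takes up the hydroxyl as a borinate that is cleaved on work-up) to 8-(9-borabicyclo[3.3.1]nonan-9-yl)octan-1-ol F10.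
  - F10 would be coupled without isolation with 2 (PdCl2(dppf), aqueous K3PO4, THF/DMF, 60 °C; B-alkyl Suzuki–Miyaura coupling) to give 5.

## Further compounds

F1 | step 8 | (5Z)-13-[3,5-bis(methoxymethoxy)phenyl]tridec-5-en-1-ol | OCCCC/C=C\CCCCCCCc1cc(OCOC)cc(OCOC)c1
F2 | step 8 | 1-[(8Z)-13-iodotridec-8-en-1-yl]-3,5-bis(methoxymethoxy)benzene | ICCCC/C=C\CCCCCCCc1cc(OCOC)cc(OCOC)c1
F3 | step 8 | butan-2-one N,N-dimethylhydrazone | CCC(C)=NN(C)C
F4 | step 8 | N,N-dimethylhydrazone of (9Z)-17-[3,5-bis(methoxymethoxy)phenyl]heptadec-9-en-3-one | CCC(=NN(C)C)CCCCC/C=C\CCCCCCCc1cc(OCOC)cc(OCOC)c1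
F5 | step 9 | racemic (9Z)-17-[3,5-bis(methoxymethoxy)phenyl]heptadec-9-en-3-ol | CCC(O)CCCCC/C=C\CCCCCCCc1cc(OCOC)cc(OCOC)c1
F6 | step 9 | (3R,9Z)-17-[3,5-bis(methoxymethoxy)phenyl]heptadec-9-en-3-yl acetate | CC[C@@H](OC(C)=O)CCCCC/C=C\CCCCCCCc1cc(OCOC)cc(OCOC)c1
F7 | step 9 | (3R,9Z)-17-[3,5-bis(methoxymethoxy)phenyl]heptadec-9-en-3-ol | CC[C@@H](O)CCCCC/C=C\CCCCCCCc1cc(OCOC)cc(OCOC)c1
F8 | step 5 | 1-[(8Z)-9-iodonon-8-en-1-yl]-3,5-bis(methoxymethoxy)benzene | I/C=C\CCCCCCCc1cc(OCOC)cc(OCOC)c1
F9 | step 5 | ethyl (5Z)-13-[3,5-bis(methoxymethoxy)phenyl]tridec-5-enoate | CCOC(=O)CCC/C=C\CCCCCCCc1cc(OCOC)cc(OCOC)c1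
F10 | step 2 | 8-(9-borabicyclo[3.3.1]nonan-9-yl)octan-1-ol | OCCCCCCCCB1C2CCCC1CCC2
A1 | alternative 1 | 2-[(3S,9Z)-17-{3,5-bis[(triisopropylsilyl)oxy]phenyl}heptadec-9-en-3-yl]-4,4,5,5-tetramethyl-1,3,2-dioxaborolane | CC[C@H](B1OC(C)(C)C(C)(C)O1)CCCCC/C=C\CCCCCCCc1cc(O[Si](C(C)C)(C(C)C)C(C)C)cc(O[Si](C(C)C)(C(C)C)C(C)C)c1
A2 | alternative 1 | (7Z)-15-{3,5-bis[(triisopropylsilyl)oxy]phenyl}pentadec-7-en-1-yl N,N-diisopropylcarbamate | CC(C)N(C(C)C)C(=O)OCCCCCC/C=C\CCCCCCCc1cc(O[Si](C(C)C)(C(C)C)C(C)C)cc(O[Si](C(C)C)(C(C)C)C(C)C)c1
A3 | alternative 1 | 2-ethyl-4,4,5,5-tetramethyl-1,3,2-dioxaborolane | CCB1OC(C)(C)C(C)(C)O1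
A4 | alternative 2 | tert-butyl{[(3S,9Z)-17-[3,5-bis(methoxymethoxy)phenyl]heptadec-9-en-3-yl]oxy}dimethylsilane | CC[C@H](O[Si](C)(C)C(C)(C)C)CCCCC/C=C\CCCCCCCc1cc(OCOC)cc(OCOC)c1
A5 | alternative 2 | (Z)-1,2-dichloroethene | Cl/C=C\Cl
A6 | alternative 2 | {7-[3,5-bis(methoxymethoxy)phenyl]heptyl}magnesium bromide | Br[Mg]CCCCCCCc1cc(OCOC)cc(OCOC)c1
A7 | alternative 2 | 1-[(8Z)-9-chloronon-8-en-1-yl]-3,5-bis(methoxymethoxy)benzene | Cl/C=C\CCCCCCCc1cc(OCOC)cc(OCOC)c1
A8 | alternative 2 | [(6S)-6-{[tert-butyl(dimethyl)silyl]oxy}octyl]magnesium bromide | CC[C@H](O[Si](C)(C)C(C)(C)C)CCCCC[Mg]Br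
A9 | alternative 3 | (3S,9Z)-17-[3,5-bis(methoxymethoxy)phenyl]heptadec-9-en-3-yl benzoate | CC[C@H](OC(=O)c1ccccc1)CCCCC/C=C\CCCCCCCc1cc(OCOC)cc(OCOC)c1
A10 | alternative 3 | 1-[(8Z)-tetradeca-8,13-dien-1-yl]-3,5-bis(methoxymethoxy)benzene | C=CCCC/C=C\CCCCCCCc1cc(OCOC)cc(OCOC)c1
A11 | alternative 3 | racemic 1-bromopropyl benzoate | CCC(Br)OC(=O)c1ccccc1
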